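We start from a ratio: the isomerisation holds isomer of the product to complex with one exchanged at 2.1 to one, and the next run hangs on when the isomer overtakes the starting complex.

    complex with two exchanged + incoming ligand ⇌ leaving ligand + complex with three exchanged (K1 = 3.1, k1 = 11 M⁻¹ s⁻¹)
    complex with one exchanged + incoming ligand ⇌ leaving ligand + complex with two exchanged (K2 = 2.1, k2 = 6.2 M⁻¹ s⁻¹)
    complex with one exchanged ⇌ isomer of the product (K3 = 2.1, k3 = 0.18 s⁻¹)
    starting complex + incoming ligand ⇌ leaving ligand + complex with one exchanged (K4 = 44, k4 = 3.8 M⁻¹ s⁻¹)

- birch: starting complex 10 mM; incoming ligand 0.800 equiv; time 1.0 min
- elm: starting complex 10 mM; incoming ligand 0.800 equiv; time 3.0 min

- which of these there is most of at the end, counted by the starting complex in it, birch (complex with two exchanged / starting complex / isomer of the product / complex with one exchanged)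
- which of these there is most of at the end, counted by the starting complex in it, elm (complex with two exchanged / starting complex / isomer of the product / complex with one exchanged)
- the largest of these amounts at the end, in percent of the starting complex charged, birch
- the largest of these amounts at the end, in percent of the starting complex charged, elm

Suppose we want the isomer of the product from little material: do we stop at birch's time or go on to elm's? The isomerisation relaxes with a half-life of 2.61 s, short against the 1.0 min of birch. So we treat complex with one exchanged and isomer of the product as one pool, of which the isomer holds 67.7 %.

Let x be the fraction of the charge still present as starting complex. Leaving the complexes with two and three exchanged aside for now, the isomer of the product, as a fraction of the charge, is that share of the rest, one minus x. Setting the two equal gives the crossing share, the pool share over one plus the pool share: 40.4 %. Any complex with two or three exchanged takes from the pool, so the starting complex must fall at least this far before the isomer leads.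

How far can it fall? We give the first exchange the whole charge of incoming ligand, the limiting reagent at 0.800 equiv, and no way back. The second-order integral then leaves a floor of 40.6 % in birch and 25.1 % in elm. The floor in birch stands just above the crossing share, so starting complex leads there. The floor in elm lies below it, so the isomer can lead, with a ceiling of 50.7 %. We commit to the isomer in elm and choose elm's time on the same charge.

The forecast names starting complex for birch at 45 % (range 41 % to 49 %) and isomer of the product for elm at 42 % (range 37 % to 47 %), saying that “material collects in the isomer”. It picks the same leaders; its numbers are estimates where ours are limits.

Birch ends with starting complex at 46.8 % and elm with isomer of the product at 40.7 %, inside the forecast's ranges. In elm the first exchange has 88 % of its turnover up to the asked time behind it at 1.50 min, when incoming ligand stands at 11.5 % of its charge. Starting complex ends at 33.5 % in elm, under the crossing share, and isomer and starting complex hold the same there at a factor of 0.910 on the incoming ligand. In the neighbour elm flask with 0.200 equiv of incoming ligand, the same integral gives a floor of 80.1 %, far above the crossing share, so starting complex should lead. Starting complex ends there at 81.0 %, with the isomer at 12.4 %.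

The constants were drawn at random within sensible limits; no experiment stands behind them.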